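**Retrosynthetic overview**

- The strategy rests on the unsubstituted C15=C15' ethene, which sits between the methyl-bearing C13=C14 and C13'=C14' alkenes. Cutting C14–C15 and C14'–C15' gives a ring-A tetraenyl C14 iodide (free 3,5,6-triol), a ring-B trienynyl C14' iodide (free 3'-OH) and a two-carbon E ethene carrying tin at one end and boron at the other.
- Each iodide is traced to a C15 aldehyde and one shared C4 iodoallyl phosphonate (olefination at C11=C12 and C11'=C12'); the C4 unit comes from propargyl alcohol.
- Ring B: C6'–C7' by Sonogashira coupling of an enol triflate with (E)-3-methylpent-2-en-4-yn-1-ol. Ring A: the same triflate is carbonylated, epoxidised (Sharpless), extended by a C5 phosphonate, and the oxirane is hydrolysed with inversion at C6 to the trans 5,6-diol.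
- Neither carbocycle is built: both come intact from ketoisophorone through (4R,6R)-actinol, which supplies C3 and C3'. The only ring formed is the ring-A oxirane (made in step 14, opened in step 17).

Key step: step 23

Remarks on the chemistry:
- Carotenoid numbering is used throughout (ring A: C1 gem-dimethyl carbon, C3 secondary carbinol, C5 methyl carbinol, C6 chain-bearing carbinol; chain C7 to C15, then C15' to C7'; ring B C6' to C1', hydroxyl on C3'). Descriptors of ring-A intermediates refer to this numbering.
- One tert-butyldiphenylsilyl (TBDPS) ether protects the secondary hydroxyl of both rings until the last step of each arm; it is chosen because it must survive aqueous acid in the ring-A arm.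
- Assumption: the commercial C5 phosphonate ester is an E-rich mixture whose anion equilibrates; only the E form is drawn.

**Common enol triflate**

Step 1
Reactants: 1 ketoisophorone (2,6,6-trimethylcyclohex-2-ene-1,4-dione)
Product: 2 (6R)-2,2,6-trimethylcyclohexane-1,4-dione ((6R)-levodione)
Conditions: OYE2 (old yellow enzyme of Saccharomyces cerevisiae), NADP+ (cat.), D-glucose, glucose dehydrogenase, phosphate buffer pH 7, 30 °C
Reagents that add atoms: none
Why: Flavin-dependent ene-reductase conjugate reduction of the enedione C=C, the reaction behind the fermentative levodione process; the enzyme pocket sets the 6R methyl centre and glucose dehydrogenase recycles the hydride.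

Step 2
Reactants: 2 (6R)-levodione
Product: 3 (4R,6R)-4-hydroxy-2,2,6-trimethylcyclohexanone ((4R,6R)-actinol)
Conditions: H2 (5 bar), Raney Ni, MeOH, rt; recrystallisation
Reagents that add atoms: none
Why: Chemoselective heterogeneous hydrogenation of the unhindered C4 carbonyl (C1 is shielded by both neighbours); hydrogen should add to the face remote from the axial C2 methyl, placing the new hydroxyl trans to the C6 methyl (4R), and the minor cis alcohol is removed by crystallisation.

Step 3
Reactants: 3 (4R,6R)-actinol
Product: 4 (4R,6R)-4-(tert-butyldiphenylsilyloxy)-2,2,6-trimethylcyclohexanone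
Conditions: TBDPSCl, imidazole, DMAP (cat.), DMF, 40 °C
Reagents that add atoms: tert-butyl(chloro)diphenylsilane, CC(C)(C)[Si](Cl)(c1ccccc1)c1ccccc1
Why: Standard imidazole-promoted silylation of a secondary alcohol; the TBDPS ether is chosen for its stability to aqueous acid.

Step 4
Reactants: 4 silyl-protected actinol
Product: 5 (4R)-4-(tert-butyldiphenylsilyloxy)-2,6,6-trimethylcyclohex-1-en-1-yl trifluoromethanesulfonate
Conditions: LiN(i-Pr)2, THF, −78 °C; PhNTf2, −78 °C → rt
Reagents that add atoms: N-phenylbis(trifluoromethanesulfonimide), O=S(=O)(N(c1ccccc1)S(=O)(=O)C(F)(F)F)C(F)(F)F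
Why: Kinetic deprotonation at the only enolisable position and O-triflation of the lithium enolate gives the tetrasubstituted enol triflate, erasing the now redundant methyl stereocentre.

**C4 iodoallyl phosphonate**

Step 5
Reactants: 6 propargyl alcohol
Product: 8 (E)-3-iodo-2-methylprop-2-en-1-ol, via alkenylalane 7 (not isolated)
Conditions: Me3Al (3 equiv), Cp2ZrCl2 (0.25 equiv), CH2Cl2, 0 °C → rt; I2, THF, −30 → 0 °C
Reagents that add atoms: trimethylaluminium, C[Al](C)C; iodine, II
Why: Negishi zirconium-catalysed carboalumination adds methyl and aluminium syn across the alkyne with methyl on the internal carbon, and iodinolysis of the C–Al bond with retention gives the E iodide.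

Step 6
Reactants: 8 (E)-3-iodo-2-methylprop-2-en-1-ol
Product: 9 (E)-3-bromo-1-iodo-2-methylprop-1-ene
Conditions: CBr4, PPh3, CH2Cl2, 0 °C
Reagents that add atoms: carbon tetrabromide, BrC(Br)(Br)Br
Why: Appel bromination of a primary allylic alcohol under neutral conditions leaves the vinyl iodide and the alkene geometry untouched.

Step 7
Reactants: 9 (E)-3-bromo-1-iodo-2-methylprop-1-ene
Product: 10 diethyl [(E)-3-iodo-2-methylprop-2-en-1-yl]phosphonate
Conditions: P(OEt)3 (neat), 90 °C
Reagents that add atoms: triethyl phosphite, CCOP(OCC)OCC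
Why: Michaelis–Arbuzov reaction of the allylic bromide; the vinyl iodide is inert to triethyl phosphite in the absence of a transition-metal catalyst.

**Ring-B arm**

Step 8
Reactants: 5 enol triflate; 11 (E)-3-methylpent-2-en-4-yn-1-ol
Product: 12 (2E)-5-[(4R)-4-(tert-butyldiphenylsilyloxy)-2,6,6-trimethylcyclohex-1-en-1-yl]-3-methylpent-2-en-4-yn-1-ol
Conditions: Pd(PPh3)4 (cat.), CuI (cat.), i-Pr2NH, DMF, rt
Reagents that add atoms: none
Why: Sonogashira coupling of a hindered enol triflate with a terminal alkyne, the slim alkyne tolerating the flanking gem-dimethyl and methyl groups; it forms C6'–C7' and keeps the E alkene of 11.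

Step 9
Reactants: 12 ring-B C15 enynol
Product: 13 (2E)-5-[(4R)-4-(tert-butyldiphenylsilyloxy)-2,6,6-trimethylcyclohex-1-en-1-yl]-3-methylpent-2-en-4-ynal
Conditions: MnO2, CH2Cl2, rt
Reagents that add atoms: none
Why: MnO2 oxidation selective for the primary allylic alcohol gives the conjugated ynenal without touching alkene geometry or the silyl ether.

Step 10
Reactants: 13 ring-B C15 ynenal; 10 iodoallyl phosphonate
Product: 14 silyl-protected ring-B trienynyl iodide (3'-O-TBDPS ether of iodide B; 9'E,11'E,13'E)
Conditions: 10, NaN(SiMe3)2, THF, −78 °C; then 13, −78 → 0 °C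
Reagents that add atoms: none
Why: Horner–Wadsworth–Emmons olefination of an enal with an allylic phosphonate anion, which should form C11'=C12' E-selectively while the iodoalkene keeps its E geometry.

Step 11
Reactants: 14 silyl-protected ring-B iodide
Product: 15 iodide B, (4R)-4-[(3E,5E,7E)-8-iodo-3,7-dimethylocta-3,5,7-trien-1-yn-1-yl]-3,5,5-trimethylcyclohex-3-en-1-ol
Conditions: TBAF, THF, rt, dark
Reagents that add atoms: none
Why: Fluoride cleavage of the silyl ether; the enyne and the vinyl iodide are inert to TBAF.

**Ring-A arm**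

Step 12
Reactants: 5 enol triflate
Product: 16 methyl (4R)-4-(tert-butyldiphenylsilyloxy)-2,6,6-trimethylcyclohex-1-ene-1-carboxylate
Conditions: Pd(OAc)2 (cat.), PPh3, CO (1 atm), Et3N, MeOH–DMF, 70 °C
Reagents that add atoms: carbon monoxide, [C-]#[O+]; methanol, CO
Why: Palladium-catalysed methoxycarbonylation of the enol triflate (oxidative addition, CO insertion, methanolysis) installs C7 as an ester.

Step 13
Reactants: 16 methyl ester
Product: 17 [(4R)-4-(tert-butyldiphenylsilyloxy)-2,6,6-trimethylcyclohex-1-en-1-yl]methanol
Conditions: i-Bu2AlH, CH2Cl2, −78 → 0 °C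
Reagents that add atoms: none
Why: DIBAL-H 1,2-reduction of the conjugated ester gives the allylic alcohol needed to direct the epoxidation.

Step 14
Reactants: 17 allylic alcohol
Product: 18 anti epoxy alcohol (5,6-epoxide of 17; oxirane oxygen on the ring face opposite the C3 silyloxy group, as in the violaxanthin end group)
Conditions: Ti(OiPr)4, D-(−)-diethyl tartrate, t-BuOOH, 4 Å MS, CH2Cl2, −20 °C
Reagents that add atoms: tert-butyl hydroperoxide, CC(C)(C)OO
Why: Sharpless asymmetric epoxidation of a tetrasubstituted allylic alcohol; with D-(−)-diethyl tartrate the titanium-bound peroxide should be delivered to the ring face opposite the C3 silyloxy group, setting C5 and C6 of the anti epoxide.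

Step 15
Reactants: 18 anti epoxy alcohol
Product: 19 anti epoxy aldehyde (C7 aldehyde on the oxirane carbon C6)
Conditions: (n-Pr4N)RuO4 (cat.), NMO, 4 Å MS, CH2Cl2, rt
Reagents that add atoms: none
Why: Ley–Griffith oxidation of the primary alcohol under neutral conditions gives the non-enolisable epoxy aldehyde without opening the oxirane.

Step 16
Reactants: 19 anti epoxy aldehyde; 20 triethyl (E)-3-methyl-4-phosphonocrotonate
Product: 21 ethyl (2E,4E)-5-[(3S,5R,6S)-5,6-epoxy-3-(tert-butyldiphenylsilyloxy)-ring A]-3-methylpenta-2,4-dienoate (C15 epoxy dienoate)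
Conditions: 20, LiN(SiMe3)2, DMPU, THF, −78 °C; then 19, −78 → 0 °C
Reagents that add atoms: none
Why: Vinylogous Horner–Wadsworth–Emmons olefination with the C5 phosphonate ester forms C7=C8 E-selectively and, with a lithium base and DMPU at low temperature, should deliver mainly the 9E dienoate (minor 9Z isomer removed by chromatography).

Step 17
Reactants: 21 C15 epoxy dienoate
Product: 22 ethyl (2E,4E)-5-[(3S,5R,6R)-5,6-dihydroxy-3-(tert-butyldiphenylsilyloxy)-ring A]-3-methylpenta-2,4-dienoate (trans 5,6-diol; 6-OH cis to the 3-silyloxy group)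
Conditions: HClO4 (0.2 M aq), THF, 0 °C
Reagents that add atoms: water, O
Why: Acid-catalysed epoxide hydrolysis in which water attacks the protonated oxirane from the rear at the allylic tertiary C6 (trans-diaxial opening, Fürst–Plattner rule), so C6 is inverted and C5 keeps its oxygen, while the ester-terminated diene disfavours charge at C8 (no furanoid rearrangement) and the acid-stable silyl ether prevents 3,6-ether formation.

Step 18
Reactants: 22 diol dienoate
Product: 23 (2E,4E)-5-[(3S,5R,6R)-5,6-dihydroxy-3-(tert-butyldiphenylsilyloxy)-ring A]-3-methylpenta-2,4-dien-1-ol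
Conditions: i-Bu2AlH (excess), CH2Cl2, −78 → −40 °C
Reagents that add atoms: none
Why: DIBAL-H reduction of the dienoate to the allylic alcohol; the two tertiary hydroxyls are carried as aluminium alkoxides and the silyl ether is inert.

Step 19
Reactants: 23 C15 allylic alcohol
Product: 24 (2E,4E)-5-[(3S,5R,6R)-5,6-dihydroxy-3-(tert-butyldiphenylsilyloxy)-ring A]-3-methylpenta-2,4-dienal
Conditions: MnO2, CH2Cl2, rt
Reagents that add atoms: none
Why: MnO2 oxidises only the primary allylic alcohol, leaving the tertiary diol and the silyl ether untouched.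

Step 20
Reactants: 24 C15 diol dienal; 10 iodoallyl phosphonate
Product: 25 silyl-protected ring-A tetraenyl iodide (3-O-TBDPS ether of iodide A; 7E,9E,11E,13E)
Conditions: 10 (4 equiv), NaN(SiMe3)2, THF, −78 °C; then 24, −78 → −20 °C, dark
Reagents that add atoms: none
Why: Horner–Wadsworth–Emmons olefination with an excess of the phosphonate anion (the tertiary hydroxyls consume part of it), the aldehyde being added to the cold anion so that carbonyl addition outruns any alkoxide chemistry; it should form C11=C12 E-selectively.

Step 21
Reactants: 25 silyl-protected ring-A iodide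
Product: 26 iodide A, (1R,2R,4S)-1-[(1E,3E,5E,7E)-8-iodo-3,7-dimethylocta-1,3,5,7-tetraen-1-yl]-2,6,6-trimethylcyclohexane-1,2,4-triol
Conditions: TBAF, THF, rt, dark
Reagents that add atoms: none
Why: Fluoride desilylation under non-acidic conditions, which the acid-labile allylic tertiary C6 alcohol and the tetraenyl iodide tolerate.

**Linchpin and union**

Step 22
Reactants: 27 ethynylboronic acid pinacol ester
Product: 28 (E)-2-(tributylstannyl)vinylboronic acid pinacol ester
Conditions: Bu3SnH, AIBN (cat.), toluene, 80 °C
Reagents that add atoms: tributyltin hydride, CCCC[SnH](CCCC)CCCC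
Why: Radical hydrostannylation of a terminal alkyne: the stannyl radical adds to the unsubstituted carbon to give the boron-stabilised vinyl radical, and reversible stannyl radical addition at 80 °C equilibrates the adduct to the E isomer.

Step 23
Reactants: 15 iodide B; 28 tin–boron linchpin; 26 iodide A
Product: 30 (3S,5R,6R,3'R)-7',8'-didehydro-5,6-dihydro-β,β-carotene-3,5,6,3'-tetrol (all-E; the target), via polyenyl boronate 29 (not isolated)
Conditions: Pd2(dba)3 (cat.), AsPh3, degassed DMF, rt, dark (15 + 28); then 26, aq K3PO4, THF, rt; chromatography and crystallisation in the dark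
Reagents that add atoms: none
Why: Zerovalent palladium inserts into the C14'–I bond of 15; without base only the tin terminus of 28 transmetalates, because the pinacol boronate cannot hand over its vinyl group until it is converted into a borate, and reductive elimination forms C14'–C15' to give polyenyl boronate 29. Adding 26 with aqueous K3PO4 then activates boron, and a second oxidative addition (C14–I), transmetalation and reductive elimination forms C14–C15. The closest known reaction type is the one-flask Stille then Suzuki–Miyaura coupling of vinyl and dienyl linchpins bearing tin and boron, as used for polyenes. No ring is closed and no stereocentre is created; both couplings are stereoretentive, so every alkene keeps the E geometry brought in by the three partners. The step needs tin to react strictly before boron and no homocoupling: the neutral-then-basic order separates the two transmetalations, a slight excess of 28 in the first stage with exclusion of oxygen and light should suppress dimers, and the trisubstituted E iodides at C14 and C14' undergo clean oxidative addition. The four free hydroxyls, including the acid-labile allylic C6–OH, should pass unchanged through these neutral to mildly basic conditions.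

**Compound list**

1 | ketoisophorone | CC1=CC(=O)CC(C)(C)C1=O | starting material
2 | (6R)-levodione | O=C1C(C)(C)CC(=O)C[C@H]1C | intermediate
3 | (4R,6R)-actinol | O=C1C(C)(C)C[C@H](O)C[C@H]1C | intermediate
4 | (4R,6R)-4-(tert-butyldiphenylsilyloxy)-2,2,6-trimethylcyclohexanone | O=C1C(C)(C)C[C@H](O[Si](c2ccccc2)(c2ccccc2)C(C)(C)C)C[C@H]1C | intermediate
5 | (4R)-4-(tert-butyldiphenylsilyloxy)-2,6,6-trimethylcyclohex-1-en-1-yl triflate | CC1=C(OS(=O)(=O)C(F)(F)F)C(C)(C)C[C@H](O[Si](c2ccccc2)(c2ccccc2)C(C)(C)C)C1 | intermediate
6 | propargyl alcohol | C#CCO | starting material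
7 | alkenylalane (dimethylaluminium alkoxide of (E)-3-(dimethylalumino)-2-methylprop-2-en-1-ol) | C[Al](C)OC/C(C)=C/[Al](C)C | intermediate
8 | (E)-3-iodo-2-methylprop-2-en-1-ol | OC/C(C)=C/I | intermediate
9 | (E)-3-bromo-1-iodo-2-methylprop-1-ene | BrC/C(C)=C/I | intermediate
10 | diethyl [(E)-3-iodo-2-methylprop-2-en-1-yl]phosphonate | CCOP(=O)(OCC)C/C(C)=C/I | intermediate
11 | (E)-3-methylpent-2-en-4-yn-1-ol | C#C/C(C)=C/CO | starting material
12 | ring-B C15 enynol silyl ether | CC1=C(C#C/C(C)=C/CO)C(C)(C)C[C@H](O[Si](c2ccccc2)(c2ccccc2)C(C)(C)C)C1 | intermediate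
13 | ring-B C15 ynenal silyl ether | CC1=C(C#C/C(C)=C/C=O)C(C)(C)C[C@H](O[Si](c2ccccc2)(c2ccccc2)C(C)(C)C)C1 | intermediate
14 | silyl-protected iodide B | CC1=C(C#C/C(C)=C/C=C/C(C)=C/I)C(C)(C)C[C@H](O[Si](c2ccccc2)(c2ccccc2)C(C)(C)C)C1 | intermediate
15 | iodide B | CC1=C(C#C/C(C)=C/C=C/C(C)=C/I)C(C)(C)C[C@H](O)C1 | intermediate
16 | methyl (4R)-4-(tert-butyldiphenylsilyloxy)-2,6,6-trimethylcyclohex-1-ene-1-carboxylate | CC1=C(C(=O)OC)C(C)(C)C[C@H](O[Si](c2ccccc2)(c2ccccc2)C(C)(C)C)C1 | intermediate
17 | [(4R)-4-(tert-butyldiphenylsilyloxy)-2,6,6-trimethylcyclohex-1-en-1-yl]methanol | CC1=C(CO)C(C)(C)C[C@H](O[Si](c2ccccc2)(c2ccccc2)C(C)(C)C)C1 | intermediate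
18 | anti epoxy alcohol | OC[C@@]12O[C@]1(C)C[C@@H](O[Si](c3ccccc3)(c3ccccc3)C(C)(C)C)CC2(C)C | intermediate
19 | anti epoxy aldehyde | O=C[C@@]12O[C@]1(C)C[C@@H](O[Si](c3ccccc3)(c3ccccc3)C(C)(C)C)CC2(C)C | intermediate
20 | triethyl (E)-3-methyl-4-phosphonocrotonate (commercial E-rich mixture) | CCOC(=O)/C=C(C)/CP(=O)(OCC)OCC | starting material
21 | C15 epoxy dienoate | CCOC(=O)/C=C(C)/C=C/[C@@]12O[C@]1(C)C[C@@H](O[Si](c3ccccc3)(c3ccccc3)C(C)(C)C)CC2(C)C | intermediate
22 | C15 trans-5,6-diol dienoate | CCOC(=O)/C=C(C)/C=C/[C@@]1(O)C(C)(C)C[C@H](O[Si](c2ccccc2)(c2ccccc2)C(C)(C)C)C[C@@]1(C)O | intermediate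
23 | C15 diol dienol | OC/C=C(C)/C=C/[C@@]1(O)C(C)(C)C[C@H](O[Si](c2ccccc2)(c2ccccc2)C(C)(C)C)C[C@@]1(C)O | intermediate
24 | C15 diol dienal | O=C/C=C(C)/C=C/[C@@]1(O)C(C)(C)C[C@H](O[Si](c2ccccc2)(c2ccccc2)C(C)(C)C)C[C@@]1(C)O | intermediate
25 | silyl-protected iodide A | I/C=C(C)/C=C/C=C(C)/C=C/[C@@]1(O)C(C)(C)C[C@H](O[Si](c2ccccc2)(c2ccccc2)C(C)(C)C)C[C@@]1(C)O | intermediate
26 | iodide A | I/C=C(C)/C=C/C=C(C)/C=C/[C@@]1(O)C(C)(C)C[C@H](O)C[C@@]1(C)O | intermediate
27 | ethynylboronic acid pinacol ester | C#CB1OC(C)(C)C(C)(C)O1 | starting material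
28 | (E)-2-(tributylstannyl)vinylboronic acid pinacol ester | CCCC[Sn](CCCC)(CCCC)/C=C/B1OC(C)(C)C(C)(C)O1 | intermediate
29 | ring-B polyenyl pinacol boronate | CC1=C(C#C/C(C)=C/C=C/C(C)=C/C=C/B2OC(C)(C)C(C)(C)O2)C(C)(C)C[C@H](O)C1 | intermediate
30 | (3S,5R,6R,3'R)-7',8'-didehydro-5,6-dihydro-β,β-carotene-3,5,6,3'-tetrol | CC1=C(C#C/C(C)=C/C=C/C(C)=C/C=C/C=C(C)/C=C/C=C(C)/C=C/[C@@]2(O)C(C)(C)C[C@H](O)C[C@@]2(C)O)C(C)(C)C[C@H](O)C1 | target

**Step count and risks**

Total step count: 23. Longest linear sequence: 15 steps (steps 1–4, 12–21 and 23).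

Steps most likely to fail:

1. Step 23. The boron end may transmetalate or protodeboronate before the tin coupling is complete, or the iodides may homocouple, so that symmetric dimers and truncated polyenes form; the polyenyl boronate may also decompose before the second coupling. The fallback sets out from 15 and returns at 30. The tin–boron linchpin is replaced by commercial (E)-1,2-bis(tributylstannyl)ethene used in two separate base-free Stille couplings. Iodide 15 is coupled with a threefold excess of the bis-stannane (Pd2(dba)3, AsPh3, DMF, rt) to give the ring-B tetraenynyl stannane F1, isolated on triethylamine-deactivated silica. F1 is then coupled with 26 under the same conditions, forming the same C14'–C15' and C14–C15 bonds without any base or boron species.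

2. Step 17. Regio- and stereocontrol in the oxirane opening may be lost: the 5-oxygen may capture the allylic cation at C8 (furanoid rearrangement), or water may enter syn to give the 6-epimer. The fallback sets out from 19 and returns at 22. Aldehyde 19 is condensed with 1-(triphenylphosphoranylidene)propan-2-one (toluene, 80 °C, Wittig) to give the epoxy enone F2. Here C8 lies next to the carbonyl and cannot carry charge, so the same aqueous HClO4/THF hydrolysis should open only at C6 with inversion and give the diol enone F3. Horner–Wadsworth–Emmons reaction of F3 with triethyl phosphonoacetate and excess NaH (THF, rt) then gives 22, the minor 9Z isomer being removed by chromatography.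

3. Step 20. The tertiary alkoxides formed from the free diol may quench the phosphonate anion or trigger retro-aldol-type cleavage of C5–C6 through the dienal, and the iodoalkene geometry may erode in the allyl anion. The fallback sets out from 24 and returns at 26. The diol is masked with N-(trimethylsilyl)imidazole (CH2Cl2, 40 °C) to give the bis(trimethylsilyl) ether dienal F4. Olefination with 10 and NaN(SiMe3)2 (one equivalent of anion, −78 °C) gives the fully silylated tetraenyl iodide F5, and TBAF (THF, rt) removes the two trimethylsilyl groups and the TBDPS ether in one operation to give 26.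

**Further compounds**

F1 | step 23 | ring-B tetraenynyl tributylstannane | CC1=C(C#C/C(C)=C/C=C/C(C)=C/C=C/[Sn](CCCC)(CCCC)CCCC)C(C)(C)C[C@H](O)C1
F2 | step 17 | anti epoxy enone (3-O-TBDPS-5,6-epoxy-β-ionone type) | CC(=O)/C=C/[C@@]12O[C@]1(C)C[C@@H](O[Si](c3ccccc3)(c3ccccc3)C(C)(C)C)CC2(C)C
F3 | step 17 | trans-5,6-diol enone | CC(=O)/C=C/[C@@]1(O)C(C)(C)C[C@H](O[Si](c2ccccc2)(c2ccccc2)C(C)(C)C)C[C@@]1(C)O
F4 | step 20 | 5,6-bis(trimethylsilyl) ether of dienal 24 | O=C/C=C(C)/C=C/[C@@]1(O[Si](C)(C)C)C(C)(C)C[C@H](O[Si](c2ccccc2)(c2ccccc2)C(C)(C)C)C[C@@]1(C)O[Si](C)(C)C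
F5 | step 20 | 5,6-bis(trimethylsilyl) ether of iodide 25 | I/C=C(C)/C=C/C=C(C)/C=C/[C@@]1(O[Si](C)(C)C)C(C)(C)C[C@H](O[Si](c2ccccc2)(c2ccccc2)C(C)(C)C)C[C@@]1(C)O[Si](C)(C)C
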